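The synthesis rests on cutting the dodecatrienyl chain between its oxygen-bound carbon (C1) and C2. The key step exploits the ether oxygen on C1: tin–lithium exchange turns this normally electrophilic O–CH2 carbon into an α-alkoxymethyllithium, which is alkylated by the complete (3E,5E,7E)-undecatrienyl bromide, so two carbons of like polarity are joined and the glycerol unit meets the whole triene in one operation. The precursor is the tributylstannylmethyl ether of (R)-solketal; the bromide arises from a cyclopropyl dienyl carbinol by homoallylic ring opening, which places the C4=C5 alkene two atoms from C2. Acetonide cleavage, primary silylation, acylation with the protected 4-hydroxybenzoic acid and desilylation complete the target.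

Key step: step 4

Assumption: the stannylmethyl iodide of step 3 and the silyl-protected benzoic acid of step 7 are taken as catalogue compounds; all triene intermediates are handled under argon, cold and shielded from light.

Step 1
Reactants: 1 cyclopropylmagnesium bromide; 2 (2E,4E)-octa-2,4-dienal
Product: 3 (2E,4E)-1-cyclopropylocta-2,4-dien-1-ol (racemic)
Conditions: THF, −78 → 0 °C; then H2O/sat. NH4Cl; chromatography on Et3N-deactivated silica
Reagents that add atoms: none
Why: Grignard 1,2-addition to the aldehyde carbonyl of a dienal is fast at low temperature and leaves the E,E-diene untouched, and the racemic carbinol centre is of no consequence because it becomes sp2 in step 2.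

Step 2
Reactants: 3 (2E,4E)-1-cyclopropylocta-2,4-dien-1-ol
Product: 4 (3E,5E,7E)-1-bromoundeca-3,5,7-triene
Conditions: MgBr2·OEt2 (2.5 equiv), Et2O, 0 °C → rt
Reagents that add atoms: magnesium bromide diethyl etherate, CCOCC.[Mg+2].[Br-].[Br-]
Why: Julia cyclopropylcarbinyl-to-homoallyl rearrangement (magnesium halide variant), in which Lewis-acid ionisation gives a cyclopropyl-substituted pentadienyl cation that bromide opens at a ring CH2 through the bisected s-trans arrangement, so the new alkene should form E while any allylic bromides from attack at the dienyl termini re-ionise and funnel to the strain-free triene.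

Step 3
Reactants: 5 (R)-solketal, [(4R)-2,2-dimethyl-1,3-dioxolan-4-yl]methanol; 6 tributyl(iodomethyl)stannane
Product: 7 tributyl({[(4S)-2,2-dimethyl-1,3-dioxolan-4-yl]methoxy}methyl)stannane (spatial arrangement of (R)-solketal; the descriptor is S only because tin raises the priority of the side chain)
Conditions: NaH, THF/DMF, 0 °C; then 6, rt
Reagents that add atoms: none
Why: Williamson etherification of the sodium alkoxide with the highly SN2-reactive α-stannyl iodide (stannylmethylation of an alcohol), which does not involve the stereocentre and to which the acetonide is inert.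

Step 4
Reactants: 7 tributyl({[(4S)-2,2-dimethyl-1,3-dioxolan-4-yl]methoxy}methyl)stannane; 4 (3E,5E,7E)-1-bromoundeca-3,5,7-triene
Product: 9 (4R)-4-({[(4E,6E,8E)-dodeca-4,6,8-trien-1-yl]oxy}methyl)-2,2-dimethyl-1,3-dioxolane, via alkoxymethyllithium 8 (not isolated)
Conditions: n-BuLi (0.98 equiv), THF, −78 °C, 15 min; then 4, DMPU, −78 → −40 °C
Reagents that add atoms: none
Why: Tin–lithium exchange (n-BuLi attacks tin and the ate complex expels the most stabilised carbanion) converts 7 into the α-alkoxymethyllithium 8, which displaces bromide from the primary CH2Br of 4 in an SN2 reaction. The closest known reaction type is Still's alkylation of α-alkoxyorganolithiums, made by tin–lithium exchange, with primary alkyl halides. No ring is closed and no stereocentre is formed; the dioxolane stereocentre is remote from the carbanion and is not touched. The step needs substitution to win over E2 elimination of 4 to a tetraene, over addition of the organolithium to the triene and over [1,2]-Wittig rearrangement of 8. This should be secured by the unhindered primary bromide, by the small, oxygen-stabilised and therefore less basic carbanion, by DMPU as an SN2-accelerating cosolvent and by keeping the mixture at or below −40 °C; n-BuLi is used in slight deficit so that none remains to attack 4.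

Step 5
Reactants: 9 (4R)-4-({[(4E,6E,8E)-dodeca-4,6,8-trien-1-yl]oxy}methyl)-2,2-dimethyl-1,3-dioxolane
Product: 10 (2S)-3-{[(4E,6E,8E)-dodeca-4,6,8-trien-1-yl]oxy}propane-1,2-diol
Conditions: AcOH/H2O (4:1), 40 °C
Reagents that add atoms: none
Why: Acid-catalysed hydrolysis of the isopropylidene acetal under conditions too weakly acidic to protonate the conjugated triene, with no C–O bond at the stereocentre being broken.

Step 6
Reactants: 10 (2S)-3-{[(4E,6E,8E)-dodeca-4,6,8-trien-1-yl]oxy}propane-1,2-diol
Product: 11 (2R)-1-[(tert-butyldimethylsilyl)oxy]-3-{[(4E,6E,8E)-dodeca-4,6,8-trien-1-yl]oxy}propan-2-ol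
Conditions: TBSCl (1.05 equiv), imidazole, CH2Cl2, −10 → 0 °C
Reagents that add atoms: tert-butyldimethylsilyl chloride, CC(C)(C)[Si](C)(C)Cl
Why: Sterically controlled silylation, the primary hydroxyl reacting much faster with the bulky silyl chloride than the flanked secondary one.

Step 7
Reactants: 11 (2R)-1-[(tert-butyldimethylsilyl)oxy]-3-{[(4E,6E,8E)-dodeca-4,6,8-trien-1-yl]oxy}propan-2-ol; 12 4-[(tert-butyldimethylsilyl)oxy]benzoic acid
Product: 13 (2R)-1-[(tert-butyldimethylsilyl)oxy]-3-{[(4E,6E,8E)-dodeca-4,6,8-trien-1-yl]oxy}propan-2-yl 4-[(tert-butyldimethylsilyl)oxy]benzoate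
Conditions: DCC, DMAP (cat.), CH2Cl2, 0 °C → rt
Reagents that add atoms: none
Why: Steglich esterification acylates the remaining secondary alcohol under neutral conditions with the C–O bond of the stereocentre untouched, both silyl ethers and the triene being inert.

Step 8
Reactants: 13 (2R)-1-[(tert-butyldimethylsilyl)oxy]-3-{[(4E,6E,8E)-dodeca-4,6,8-trien-1-yl]oxy}propan-2-yl 4-[(tert-butyldimethylsilyl)oxy]benzoate
Product: 14 (2S)-1-{[(4E,6E,8E)-dodeca-4,6,8-trien-1-yl]oxy}-3-hydroxypropan-2-yl 4-hydroxybenzoate (CNP0352133.1)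
Conditions: TBAF/AcOH (1:1.2, 3 equiv), THF, 0 °C → rt; rapid chromatography on neutral silica
Reagents that add atoms: none
Why: Fluoride-mediated desilylation cleaves the aryl and the primary alkyl silyl ether, and the acetic acid buffer keeps the medium near neutral so that the 2-O-aroyl group should not migrate to the liberated primary hydroxyl.

Compound list
1 | cyclopropylmagnesium bromide | Br[Mg]C1CC1 | starting material
2 | (2E,4E)-octa-2,4-dienal | CCC/C=C/C=C/C=O | starting material
3 | (2E,4E)-1-cyclopropylocta-2,4-dien-1-ol (racemic) | CCC/C=C/C=C/C(O)C1CC1 | intermediate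
4 | (3E,5E,7E)-1-bromoundeca-3,5,7-triene | CCC/C=C/C=C/C=C/CCBr | intermediate
5 | (R)-solketal, [(4R)-2,2-dimethyl-1,3-dioxolan-4-yl]methanol | OC[C@@H]1COC(C)(C)O1 | starting material
6 | tributyl(iodomethyl)stannane | CCCC[Sn](CCCC)(CCCC)CI | starting material
7 | tributyl({[(4S)-2,2-dimethyl-1,3-dioxolan-4-yl]methoxy}methyl)stannane | CCCC[Sn](CCCC)(CCCC)COC[C@@H]1COC(C)(C)O1 | intermediate
8 | ({[(4R)-2,2-dimethyl-1,3-dioxolan-4-yl]methoxy}methyl)lithium | [Li]COC[C@@H]1COC(C)(C)O1 | intermediate
9 | (4R)-4-({[(4E,6E,8E)-dodeca-4,6,8-trien-1-yl]oxy}methyl)-2,2-dimethyl-1,3-dioxolane | CCC/C=C/C=C/C=C/CCCOC[C@@H]1COC(C)(C)O1 | intermediate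
10 | (2S)-3-{[(4E,6E,8E)-dodeca-4,6,8-trien-1-yl]oxy}propane-1,2-diol | CCC/C=C/C=C/C=C/CCCOC[C@@H](O)CO | intermediate
11 | (2R)-1-[(tert-butyldimethylsilyl)oxy]-3-{[(4E,6E,8E)-dodeca-4,6,8-trien-1-yl]oxy}propan-2-ol | CCC/C=C/C=C/C=C/CCCOC[C@@H](O)CO[Si](C)(C)C(C)(C)C | intermediate
12 | 4-[(tert-butyldimethylsilyl)oxy]benzoic acid | CC(C)(C)[Si](C)(C)Oc1ccc(C(=O)O)cc1 | starting material
13 | (2R)-1-[(tert-butyldimethylsilyl)oxy]-3-{[(4E,6E,8E)-dodeca-4,6,8-trien-1-yl]oxy}propan-2-yl 4-[(tert-butyldimethylsilyl)oxy]benzoate | CCC/C=C/C=C/C=C/CCCOC[C@H](CO[Si](C)(C)C(C)(C)C)OC(=O)c1ccc(O[Si](C)(C)C(C)(C)C)cc1 | intermediate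
14 | (2S)-1-{[(4E,6E,8E)-dodeca-4,6,8-trien-1-yl]oxy}-3-hydroxypropan-2-yl 4-hydroxybenzoate | CCC/C=C/C=C/C=C/CCCOC[C@H](CO)OC(=O)c1ccc(O)cc1 | target

Total step count: 8
Longest linear sequence: 7 steps (steps 1, 2, 4, 5, 6, 7, 8)

Steps most likely to fail

Step 4. E2 elimination of HBr from 4 to a conjugated tetraene (its C2–H bonds are allylic to the triene), addition of the organolithium to the triene, or lithium–bromine exchange may outrun substitution. The fallback sets out from 7 and comes back at 9; it keeps the same carbanion but moves triene construction after the union. Lithium reagent 8, generated as before, is alkylated with the saturated electrophile (3-bromopropoxy)(tert-butyl)dimethylsilane to give (4R)-4-({4-[(tert-butyldimethylsilyl)oxy]butoxy}methyl)-2,2-dimethyl-1,3-dioxolane F1. TBAF in THF frees 4-{[(4R)-2,2-dimethyl-1,3-dioxolan-4-yl]methoxy}butan-1-ol F2. Mitsunobu reaction with 1-phenyl-1H-tetrazole-5-thiol (PPh3, DIAD, THF) gives 5-[(4-{[(4R)-2,2-dimethyl-1,3-dioxolan-4-yl]methoxy}butyl)sulfanyl]-1-phenyl-1H-tetrazole F3, and oxidation with ammonium molybdate/H2O2 in EtOH gives 5-[(4-{[(4R)-2,2-dimethyl-1,3-dioxolan-4-yl]methoxy}butyl)sulfonyl]-1-phenyl-1H-tetrazole F4. Julia–Kocienski olefination of F4 with dienal 2 (KHMDS, DME, −60 °C → rt) should then build the C4=C5 alkene of 9, any 4Z isomer being equilibrated with catalytic iodine.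

Step 2. Bromide capture at the dienyl termini of the cation, erosion of E geometry by bond rotation in the delocalised cation, or acid-induced oligomerisation of the triene may lower the purity of 4. The fallback sets out from 2 and comes back at 4. Wittig reaction of 2 with the ylide from (3-hydroxypropyl)triphenylphosphonium bromide (2 equiv NaHMDS, THF, −78 °C → rt) should give the trienol as a 3Z/3E mixture rich in (3Z,5E,7E)-undeca-3,5,7-trien-1-ol F5. Catalytic iodine in CH2Cl2 under ambient light equilibrates this to (3E,5E,7E)-undeca-3,5,7-trien-1-ol F6, and Appel bromination (CBr4, PPh3, CH2Cl2, 0 °C) converts F6 into 4.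

Step 8. Migration of the aroyl group from the secondary to the freshly liberated primary oxygen, under fluoride or on silica, would give the regioisomeric primary ester. The fallback sets out from 10 and comes back at 14; it replaces both silyl groups by acyl-type groups that are removed at near-neutral pH. Primary-selective acylation of diol 10 with levulinic acid (DCC, cat. DMAP, CH2Cl2, −20 °C) gives (2R)-3-{[(4E,6E,8E)-dodeca-4,6,8-trien-1-yl]oxy}-2-hydroxypropyl 4-oxopentanoate F7. Steglich esterification with commercial 4-acetoxybenzoic acid gives (2R)-1-{[(4E,6E,8E)-dodeca-4,6,8-trien-1-yl]oxy}-3-[(4-oxopentanoyl)oxy]propan-2-yl 4-(acetyloxy)benzoate F8. Hydrazine hydrate/AcOH in pyridine (0 °C, degassed) should then remove the levulinoyl group and the aryl acetate together to give 14.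

Further compounds
F1 | step 4 | (4R)-4-({4-[(tert-butyldimethylsilyl)oxy]butoxy}methyl)-2,2-dimethyl-1,3-dioxolane | CC(C)(C)[Si](C)(C)OCCCCOC[C@@H]1COC(C)(C)O1
F2 | step 4 | 4-{[(4R)-2,2-dimethyl-1,3-dioxolan-4-yl]methoxy}butan-1-ol | OCCCCOC[C@@H]1COC(C)(C)O1
F3 | step 4 | 5-[(4-{[(4R)-2,2-dimethyl-1,3-dioxolan-4-yl]methoxy}butyl)sulfanyl]-1-phenyl-1H-tetrazole | c1ccccc1-n1nnnc1SCCCCOC[C@@H]1COC(C)(C)O1
F4 | step 4 | 5-[(4-{[(4R)-2,2-dimethyl-1,3-dioxolan-4-yl]methoxy}butyl)sulfonyl]-1-phenyl-1H-tetrazole | O=S(=O)(CCCCOC[C@@H]1COC(C)(C)O1)c1nnnn1-c1ccccc1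
F5 | step 2 | (3Z,5E,7E)-undeca-3,5,7-trien-1-ol | CCC/C=C/C=C/C=C\CCO
F6 | step 2 | (3E,5E,7E)-undeca-3,5,7-trien-1-ol | CCC/C=C/C=C/C=C/CCO
F7 | step 8 | (2R)-3-{[(4E,6E,8E)-dodeca-4,6,8-trien-1-yl]oxy}-2-hydroxypropyl 4-oxopentanoate | CCC/C=C/C=C/C=C/CCCOC[C@@H](O)COC(=O)CCC(C)=O
F8 | step 8 | (2R)-1-{[(4E,6E,8E)-dodeca-4,6,8-trien-1-yl]oxy}-3-[(4-oxopentanoyl)oxy]propan-2-yl 4-(acetyloxy)benzoate | CCC/C=C/C=C/C=C/CCCOC[C@H](COC(=O)CCC(C)=O)OC(=O)c1ccc(OC(C)=O)cc1
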